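Retrosynthesis: the ring bond C1–C10 is cut first (alkenyl bromide plus aldehyde), then O–C6 and C7=C11 of the butenolide together with O–C13, then C8–C9, C7–C8 and C6–C7 around a dithiane carbon that stands for the C7 ketone.
Forward: nerol supplies C1–C6 and C15, and its 2Z double bond becomes C4=C5; 1,3-dithiane brings C7, DMF C8 and allene C9/C10/C14. The open chain is oxidised at C6, the lactone ring (ring B) is annulated, the prenyl end is cut back to the C1 aldehyde, and the ten-membered ring (ring A) closes last.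
Enabling feature: C6 is at once allylic to C4=C5 and α to the C7 carbonyl, so a sulfonate there is SN2-active and sits 1,2 to a ketone. A carboxylate carrying a latent phosphonate carbanion at C11 can bind C6 through oxygen and olefinate C7, closing the five-membered ring O–C6–C7=C11–C12, while acetate enters at C13 as third component.
Stereochemistry: C8 by reagent control (isopinocampheylborane from (+)-α-pinene); C6 by enolate hydroxylation with a camphor-derived oxaziridine, then inversion in the key step; C1 by the macrocyclic ring closure; 4Z from nerol.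

Key step: step 10

Assumption: the SMILES is read as 4Z (C3 and C6 cis on C4=C5) with 1R, 6R, 8S; germacrane numbering is used for atoms throughout.

Step 1
Reactants: 1 nerol
Product: 2 neryl bromide
Conditions: PBr3, pyridine (cat.), Et2O, −10 °C
Reagents that add atoms: phosphorus tribromide, BrP(Br)Br
Why: Bromination of the primary allylic alcohol with PBr3 (SN2 on the bromophosphite) should give the bromide with the 2Z alkene, the future C4=C5, intact.

Step 2
Reactants: 3 1,3-dithiane; 2 neryl bromide
Product: 5 2-[(2Z)-3,7-dimethylocta-2,6-dien-1-yl]-1,3-dithiane, via 2-lithio-1,3-dithiane 4 (not isolated)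
Conditions: n-BuLi, THF, −30 °C; then 2, −78 to 0 °C
Reagents that add atoms: none
Why: Corey–Seebach alkylation, in which the lithiated dithiane (acyl anion equivalent for C7) displaces the primary allylic bromide by SN2 and forms the C6–C7 bond.

Step 3
Reactants: 5 2-[(2Z)-3,7-dimethylocta-2,6-dien-1-yl]-1,3-dithiane
Product: 7 2-[(2Z)-3,7-dimethylocta-2,6-dien-1-yl]-1,3-dithiane-2-carbaldehyde, via 2-lithio derivative 6 (not isolated)
Conditions: n-BuLi, THF, −30 °C; then DMF, −78 °C to rt; H2O
Reagents that add atoms: N,N-dimethylformamide, CN(C)C=O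
Why: A second Corey–Seebach metalation and formylation with DMF should install C8 as a non-enolisable aldehyde next to the masked C7 ketone.

Step 4
Reactants: 7 2-[(2Z)-3,7-dimethylocta-2,6-dien-1-yl]-1,3-dithiane-2-carbaldehyde; 8 allene
Product: 11 (1S)-3-bromo-1-{2-[(2Z)-3,7-dimethylocta-2,6-dien-1-yl]-1,3-dithian-2-yl}but-3-en-1-ol, via 2-bromoallyl(diisopinocampheyl)borane 9 (not isolated), via borinate ester 10 (not isolated)
Conditions: (−)-Ipc2BBr [from (+)-α-pinene], 8, CH2Cl2, −78 °C; then 7, −78 °C; then MeOH, aq. NaHCO3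
Reagents that add atoms: (−)-B-bromodiisopinocampheylborane, BrB([C@@H]1C[C@@H]2C[C@H]([C@H]1C)C2(C)C)[C@@H]1C[C@@H]2C[C@H]([C@H]1C)C2(C)C
Why: Bromoboration of allene puts boron on the terminal and bromine on the central carbon, and the resulting 2-bromoallylborane should add by Brown allylboration through a chair transition state in which the isopinocampheyl groups direct attack to the face giving the 8S carbinol (the sense known for α-branched aldehydes), bringing in C9, C10, C14 and the alkenyl bromide at once.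

Step 5
Reactants: 11 (1S)-3-bromo-1-{2-[(2Z)-3,7-dimethylocta-2,6-dien-1-yl]-1,3-dithian-2-yl}but-3-en-1-ol
Product: 12 (1S)-3-bromo-1-{2-[(2Z)-3,7-dimethylocta-2,6-dien-1-yl]-1,3-dithian-2-yl}but-3-en-1-yl acetate
Conditions: Ac2O, Et3N, DMAP (cat.), CH2Cl2, rt
Reagents that add atoms: acetic anhydride, CC(=O)OC(C)=O
Why: DMAP-catalysed acylation of the hindered secondary alcohol should place the C8 acetate with retention.

Step 6
Reactants: 12 (1S)-3-bromo-1-{2-[(2Z)-3,7-dimethylocta-2,6-dien-1-yl]-1,3-dithian-2-yl}but-3-en-1-yl acetate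
Product: 13 (4S,7Z)-2-bromo-8,12-dimethyl-5-oxotrideca-1,7,11-trien-4-yl acetate
Conditions: PhI(OCOCF3)2, MeCN/H2O (9:1), 0 °C
Reagents that add atoms: water, O
Why: Oxidative dethioacetalisation with the trivalent iodine reagent is fast at sulfur and should leave the three C=C bonds, the acetate and the alkenyl bromide untouched while unveiling the C7 ketone.

Step 7
Reactants: 13 (4S,7Z)-2-bromo-8,12-dimethyl-5-oxotrideca-1,7,11-trien-4-yl acetate
Product: 15 (4S,6S,7Z)-2-bromo-6-hydroxy-8,12-dimethyl-5-oxotrideca-1,7,11-trien-4-yl acetate, via sodium enolate 14 (not isolated)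
Conditions: NaN(SiMe3)2, THF, −78 °C; then (+)-(camphorsulfonyl)oxaziridine, −78 °C; AcOH
Reagents that add atoms: (+)-(camphorsulfonyl)oxaziridine, CC1(C)[C@@H]2CC[C@]13CS(=O)(=O)N4O[C@@]34C2
Why: Davis enolate hydroxylation, in which kinetic deprotonation should occur at the C6 methylene (allylic and α to the ketone) and the camphor-derived oxaziridine should deliver oxygen to the α-carbon to give the 6S alcohol by analogy with deoxybenzoin-type enolates, with the C8 acetoxy centre expected to reinforce that face.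

Step 8
Reactants: 15 (4S,6S,7Z)-2-bromo-6-hydroxy-8,12-dimethyl-5-oxotrideca-1,7,11-trien-4-yl acetate
Product: 16 (4S,6S,7Z)-2-bromo-6-(methanesulfonyloxy)-8,12-dimethyl-5-oxotrideca-1,7,11-trien-4-yl acetate
Conditions: Ms2O, Et3N, CH2Cl2, −20 °C; used crude
Reagents that add atoms: methanesulfonic anhydride, CS(=O)(=O)OS(C)(=O)=O
Why: O-Sulfonylation with the anhydride (no nucleophilic chloride present) should turn the C6 hydroxyl into a leaving group with retention of configuration.

Step 9
Reactants: 17 (diethoxyphosphoryl)acetic acid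
Product: 18 2-(diethoxyphosphoryl)prop-2-enoic acid
Conditions: (CH2O)n, piperidinium acetate (cat.), toluene, 90 °C, −H2O
Reagents that add atoms: formaldehyde (as paraformaldehyde), C=O
Why: Knoevenagel methylenation of the active methylene with formaldehyde, the standard entry to 2-phosphonoacrylates, should give the acid that becomes C11, C12 and C13.

Step 10
Reactants: 16 (4S,6S,7Z)-2-bromo-6-(methanesulfonyloxy)-8,12-dimethyl-5-oxotrideca-1,7,11-trien-4-yl acetate; 18 2-(diethoxyphosphoryl)prop-2-enoic acid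
Product: 21 (5R)-4-[(1S)-1-acetoxy-3-bromobut-3-en-1-yl]-3-(acetoxymethyl)-5-[(1Z)-2,6-dimethylhepta-1,5-dien-1-yl]furan-2(5H)-one, via phosphonoacrylate ester 19 (not isolated), via cesium carbanion 20 (not isolated)
Conditions: 18, Cs2CO3, DMF, 0 °C; then 16, 0 °C to rt; then CsOAc, rt
Reagents that add atoms: cesium acetate, [Cs+].CC(=O)[O-]
Why: Proposed new method: the cesium carboxylate of 18 displaces the C6 mesylate by SN2 (forming O–C6 with inversion, 6S to 6R), acetate then adds to the vinylphosphonate terminus C13 of ester 19, and the phosphonate-stabilised carbanion 20 at C11 attacks the adjacent C7 ketone and collapses by Horner–Wadsworth–Emmons loss of diethyl phosphate to give C7=C11. The closest known reactions are the one-pot carboxylate alkylation/intramolecular HWE route to butenolides from α-halo or α-sulfonyloxy ketones and the tandem Michael/HWE reactions of 2-(diethoxyphosphoryl)acrylates with carbon, nitrogen, sulfur and alkoxide nucleophiles; new is a carboxylate as Michael donor, whose reversible addition should be drained by the fast intramolecular olefination. The lactone ring O–C6–C7=C11–C12 closes by 5-exo-trig addition of C11 to the C7 carbonyl. The only new stereocenter, C6, is set by inversion of the 6S sulfonate, and C8 is not touched. The step needs attack at C6 (secured by α-keto and allylic activation of the secondary sulfonate, with SN2' disfavoured at the fully substituted C4), the right order of the two carboxylates (CsOAc is added only after 16 is consumed) and survival of the acidic C6–H (weakly basic, amine-free medium).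

Step 11
Reactants: 21 (5R)-4-[(1S)-1-acetoxy-3-bromobut-3-en-1-yl]-3-(acetoxymethyl)-5-[(1Z)-2,6-dimethylhepta-1,5-dien-1-yl]furan-2(5H)-one
Product: 23 (4Z)-5-{(2R)-3-[(1S)-1-acetoxy-3-bromobut-3-en-1-yl]-4-(acetoxymethyl)-5-oxo-2,5-dihydrofuran-2-yl}-4-methylpent-4-enal, via vicinal diol 22 (not isolated)
Conditions: OsO4 (cat.), NaIO4, 2,6-lutidine, dioxane/H2O (3:1), rt
Reagents that add atoms: osmium tetroxide, O=[Os](=O)(=O)=O; sodium periodate, [Na+].[O-]I(=O)(=O)=O
Why: Lemieux–Johnson cleavage, in which OsO4 should dihydroxylate the electron-rich terminal trisubstituted alkene in preference to C4=C5 (deactivated by the allylic lactone oxygen), the alkenyl bromide and the butenolide, and periodate cleaves the diol to the C1 aldehyde.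

Step 12
Reactants: 23 (4Z)-5-{(2R)-3-[(1S)-1-acetoxy-3-bromobut-3-en-1-yl]-4-(acetoxymethyl)-5-oxo-2,5-dihydrofuran-2-yl}-4-methylpent-4-enal
Product: 24 8α,13-diacetoxy-1β-hydroxygermacra-4,7(11),10(14)-trien-6α,12-olide (1R,4Z,6R,8S)
Conditions: CrCl2 (excess), NiCl2 (cat.), DMSO, rt, high dilution (slow addition); aq. work-up
Reagents that add atoms: none
Why: Intramolecular Nozaki–Hiyama–Kishi coupling of the C10 alkenyl bromide with the C1 aldehyde closes ring A, tolerates the acetates and the butenolide, and is expected to give the 1R (1β) alcohol by addition to the peripheral face of the aldehyde in the ring-closing conformer (substrate control).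

Compound list
1 | nerol, (2Z)-3,7-dimethylocta-2,6-dien-1-ol | OC/C=C(/C)CCC=C(C)C | starting material
2 | neryl bromide, (2Z)-1-bromo-3,7-dimethylocta-2,6-diene | BrC/C=C(/C)CCC=C(C)C | intermediate
3 | 1,3-dithiane | C1CSCSC1 | starting material
4 | 2-lithio-1,3-dithiane | [Li]C1SCCCS1 | intermediate
5 | 2-[(2Z)-3,7-dimethylocta-2,6-dien-1-yl]-1,3-dithiane | C1(C/C=C(/C)CCC=C(C)C)SCCCS1 | intermediate
6 | 2-lithio derivative of 5 | [Li]C1(C/C=C(/C)CCC=C(C)C)SCCCS1 | intermediate
7 | 2-[(2Z)-3,7-dimethylocta-2,6-dien-1-yl]-1,3-dithiane-2-carbaldehyde | O=CC1(C/C=C(/C)CCC=C(C)C)SCCCS1 | intermediate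
8 | allene (propa-1,2-diene) | C=C=C | starting material
9 | (2-bromoprop-2-en-1-yl)diisopinocampheylborane, isopinocampheyl groups from (+)-α-pinene | C=C(Br)CB([C@@H]1C[C@@H]2C[C@H]([C@H]1C)C2(C)C)[C@@H]1C[C@@H]2C[C@H]([C@H]1C)C2(C)C | intermediate
10 | O-(diisopinocampheylboryl) derivative (borinate ester) of 11 | C=C(Br)C[C@H](OB([C@@H]2C[C@@H]3C[C@H]([C@H]2C)C3(C)C)[C@@H]2C[C@@H]3C[C@H]([C@H]2C)C3(C)C)C1(C/C=C(/C)CCC=C(C)C)SCCCS1 | intermediate
11 | (1S)-3-bromo-1-{2-[(2Z)-3,7-dimethylocta-2,6-dien-1-yl]-1,3-dithian-2-yl}but-3-en-1-ol | C=C(Br)C[C@H](O)C1(C/C=C(/C)CCC=C(C)C)SCCCS1 | intermediate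
12 | (1S)-3-bromo-1-{2-[(2Z)-3,7-dimethylocta-2,6-dien-1-yl]-1,3-dithian-2-yl}but-3-en-1-yl acetate | C=C(Br)C[C@H](OC(C)=O)C1(C/C=C(/C)CCC=C(C)C)SCCCS1 | intermediate
13 | (4S,7Z)-2-bromo-8,12-dimethyl-5-oxotrideca-1,7,11-trien-4-yl acetate | C=C(Br)C[C@H](OC(C)=O)C(=O)C/C=C(/C)CCC=C(C)C | intermediate
14 | sodium enolate of 13 (enolate double bond between C6 and C7 of the target numbering) | C=C(Br)C[C@H](OC(C)=O)C([O-])=C/C=C(/C)CCC=C(C)C.[Na+] | intermediate
15 | (4S,6S,7Z)-2-bromo-6-hydroxy-8,12-dimethyl-5-oxotrideca-1,7,11-trien-4-yl acetate | C=C(Br)C[C@H](OC(C)=O)C(=O)[C@@H](O)/C=C(/C)CCC=C(C)C | intermediate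
16 | (4S,6S,7Z)-2-bromo-6-(methanesulfonyloxy)-8,12-dimethyl-5-oxotrideca-1,7,11-trien-4-yl acetate | C=C(Br)C[C@H](OC(C)=O)C(=O)[C@@H](OS(C)(=O)=O)/C=C(/C)CCC=C(C)C | intermediate
17 | (diethoxyphosphoryl)acetic acid | CCOP(=O)(CC(=O)O)OCC | starting material
18 | 2-(diethoxyphosphoryl)prop-2-enoic acid | C=C(C(=O)O)P(=O)(OCC)OCC | intermediate
19 | (4S,6R,7Z)-4-acetoxy-2-bromo-8,12-dimethyl-5-oxotrideca-1,7,11-trien-6-yl 2-(diethoxyphosphoryl)prop-2-enoate | C=C(Br)C[C@H](OC(C)=O)C(=O)[C@H](OC(=O)C(=C)P(=O)(OCC)OCC)/C=C(/C)CCC=C(C)C | intermediate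
20 | cesium salt of the C11 carbanion formed from 19 by addition of acetate (3-acetoxy-2-(diethoxyphosphoryl)propanoate ester, deprotonated at C2) | C=C(Br)C[C@H](OC(C)=O)C(=O)[C@H](OC(=O)[C-](COC(C)=O)P(=O)(OCC)OCC)/C=C(/C)CCC=C(C)C.[Cs+] | intermediate
21 | (5R)-4-[(1S)-1-acetoxy-3-bromobut-3-en-1-yl]-3-(acetoxymethyl)-5-[(1Z)-2,6-dimethylhepta-1,5-dien-1-yl]furan-2(5H)-one | C=C(Br)C[C@H](OC(C)=O)C1=C(COC(C)=O)C(=O)O[C@@H]1/C=C(/C)CCC=C(C)C | intermediate
22 | 5,6-diol of the side chain of 21, (5R)-4-[(1S)-1-acetoxy-3-bromobut-3-en-1-yl]-3-(acetoxymethyl)-5-[(1Z)-5,6-dihydroxy-2,6-dimethylhept-1-en-1-yl]furan-2(5H)-one, both epimers at the secondary carbinol | C=C(Br)C[C@H](OC(C)=O)C1=C(COC(C)=O)C(=O)O[C@@H]1/C=C(/C)CCC(O)C(C)(C)O | intermediate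
23 | (4Z)-5-{(2R)-3-[(1S)-1-acetoxy-3-bromobut-3-en-1-yl]-4-(acetoxymethyl)-5-oxo-2,5-dihydrofuran-2-yl}-4-methylpent-4-enal | C=C(Br)C[C@H](OC(C)=O)C1=C(COC(C)=O)C(=O)O[C@@H]1/C=C(/C)CCC=O | intermediate
24 | 8α,13-diacetoxy-1β-hydroxygermacra-4,7(11),10(14)-trien-6α,12-olide (1R,4Z,6R,8S) | C=C1C[C@H](OC(C)=O)C2=C(COC(C)=O)C(=O)O[C@@H]2/C=C(/C)CC[C@H]1O | target

Total step count: 12. Longest linear sequence: 11 steps (steps 1 to 8 and 10 to 12, from nerol); step 9 is a one-step branch.

Steps most likely to fail: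

Step 10 (proposed new method). The addition of acetate to the vinylphosphonate may be too reversible or too slow, so that enolisation and epimerisation at C6 of the α-acyloxy ketone, or participation of the C8 acetate in the displacement, competes with ring closure. The fallback uses known chemistry. From 16 the same carboxylate displacement is run alone and ester 19 is isolated. It is then treated with 4-methoxybenzyl alcohol and catalytic Cs2CO3 in THF at 0 °C; alkoxide conjugate addition to a 2-phosphonoacrylate followed by intramolecular HWE is established for this reagent class and should give the 13-O-(4-methoxybenzyl) butenolide F1. DDQ in wet CH2Cl2 removes the benzylic ether to give the 13-hydroxy butenolide F2, and Ac2O/pyridine returns to the route at 21.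

Step 7. Oxygen transfer to the acyclic enolate may show poor facial selectivity, and deprotonation toward C8 or acetyl migration may intrude. In the fallback, 13 is hydroxylated with racemic trans-2-(phenylsulfonyl)-3-phenyloxaziridine, without reagent bias, and the two C6 epimers are separated. Compound 15 continues as planned. Its epimer, the (4S,6R,7Z)-6-hydroxy ketone F3, is esterified with 18 (DCC, CH2Cl2, 0 °C) with retention instead of inversion. This gives the same ester 19, which CsOAc converts into 21, so both epimers converge on the route at 21.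

Step 12. The macrocyclic addition may proceed with low or wrong facial selectivity at C1, or ring closure may be slow against oligomerisation. In the fallback, C1 is set by reagent control after ring closure. From 23 the coupling is run as before and the 1-epimer, the (1S) alcohol F4, or the epimer mixture is oxidised with Dess–Martin periodinane to the ring enone F5 (C1 ketone conjugated with the exocyclic methylene). This is reduced with (S)-2-methyl-CBS-oxazaborolidine and catecholborane in toluene at −78 °C, which should deliver hydride to give the 1R alcohol, returning to the route at 24.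

Further compounds
F1 | step 10 | (5R)-4-[(1S)-1-acetoxy-3-bromobut-3-en-1-yl]-5-[(1Z)-2,6-dimethylhepta-1,5-dien-1-yl]-3-{[(4-methoxybenzyl)oxy]methyl}furan-2(5H)-one | C=C(Br)C[C@H](OC(C)=O)C1=C(COCc2ccc(OC)cc2)C(=O)O[C@@H]1/C=C(/C)CCC=C(C)C
F2 | step 10 | (5R)-4-[(1S)-1-acetoxy-3-bromobut-3-en-1-yl]-5-[(1Z)-2,6-dimethylhepta-1,5-dien-1-yl]-3-(hydroxymethyl)furan-2(5H)-one | C=C(Br)C[C@H](OC(C)=O)C1=C(CO)C(=O)O[C@@H]1/C=C(/C)CCC=C(C)C
F3 | step 7 | (4S,6R,7Z)-2-bromo-6-hydroxy-8,12-dimethyl-5-oxotrideca-1,7,11-trien-4-yl acetate | C=C(Br)C[C@H](OC(C)=O)C(=O)[C@H](O)/C=C(/C)CCC=C(C)C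
F4 | step 12 | 1-epimer of 24, 8α,13-diacetoxy-1α-hydroxygermacra-4,7(11),10(14)-trien-6α,12-olide (1S,4Z,6R,8S) | C=C1C[C@H](OC(C)=O)C2=C(COC(C)=O)C(=O)O[C@@H]2/C=C(/C)CC[C@@H]1O
F5 | step 12 | 8α,13-diacetoxy-1-oxogermacra-4,7(11),10(14)-trien-6α,12-olide (4Z,6R,8S) | C=C1C[C@H](OC(C)=O)C2=C(COC(C)=O)C(=O)O[C@@H]2/C=C(/C)CCC1=O
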